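The plan takes ring A apart rather than ring C. In flavanone numbering, C8a and C7 bear meta-related oxygens, C6 next to the 7-hydroxyl bears prenyl, and the C8a oxygen (O1) already sits on the benzylic stereocentre C2. An ethynyl group attached to that oxygen can thus serve as C8a–C8, while a prenyl-substituted alkenyl diazo ketone brings C7, C4a, C5 and C6. A single Wolff rearrangement/vinylketene–alkyne benzannulation then grows the complete arene, with free 7-OH and hydrogen at C4a, and leaves C2 and C3 alone. The precursor is the ethynyl ether of an anti-(1R,2S)-1-arylglycerol whose other two oxygens are tied up as an acetonide. Ring C is closed afterwards by acylation at C4a.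

Key step: step 9

Remarks on the chemistry
- Prenyl means 3-methylbut-2-en-1-yl. Atom labels (C2, C3, C4, C4a and so on) follow flavanone numbering in all intermediates.
- The target SMILES encodes (2R,3R), the 2,3-trans flavanonol. While C4 is still a CH2O carbon, the same spatial arrangement at C3 carries the descriptor S.
- A potassium alkoxide on C2 next to a silyl ether on C3 would invite O-to-O silyl migration. O3 and O4 are therefore held in an acetonide until ring A exists, and silyl ethers go on only when no alkoxide is generated any more.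
- The ring B phenol carries a triisopropylsilyl group, which resists alkoxides and alkyllithiums better than a smaller silyl group.
- C3 comes from the chiral pool. C2 is set by reduction of an aryl ketone, which avoids a substitution at a para-oxygenated benzylic carbon where ionisation could erode configuration.

Step 1
Reactants: 1 4-bromophenol; 2 prenyl bromide
Product: 3 4-bromo-2-prenylphenol
Conditions: NaH (1.05 equiv), toluene, 0 °C; then 2, 0 °C → rt
Reagents that add atoms: none
Why: Ortho C-allylation of a sodium phenoxide in a non-polar solvent, where the tight ion pair shields oxygen and steers the primary end of prenyl bromide to the free ortho carbon, is the classical entry to 2-prenylphenols, and the para position is blocked by bromine.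

Step 2
Reactants: 3 4-bromo-2-prenylphenol
Product: 4 (4-bromo-2-prenylphenoxy)triisopropylsilane
Conditions: TIPSCl, imidazole, DMF, rt
Reagents that add atoms: triisopropylsilyl chloride, CC(C)[Si](Cl)(C(C)C)C(C)C
Why: Standard imidazole-promoted silylation of a phenol, the bulky silyl group being chosen because it must later withstand an aryllithium, a potassium alkoxide and n-BuLi.

Step 3
Reactants: 5 methyl (S)-2,2-dimethyl-1,3-dioxolane-4-carboxylate
Product: 6 (S)-N-methoxy-N,2,2-trimethyl-1,3-dioxolane-4-carboxamide
Conditions: MeNH(OMe)·HCl, i-PrMgCl, THF, −20 → 0 °C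
Reagents that add atoms: N,O-dimethylhydroxylamine hydrochloride, CNOC.Cl
Why: Aminolysis of the ester by the magnesium amide of N,O-dimethylhydroxylamine (Weinreb amide formation) is fast at low temperature and leaves the stereocentre next to the carbonyl group, the future C3, unchanged.

Step 4
Reactants: 4 (4-bromo-2-prenylphenoxy)triisopropylsilane; 6 (S)-N-methoxy-N,2,2-trimethyl-1,3-dioxolane-4-carboxamide
Product: 8 (S)-(2,2-dimethyl-1,3-dioxolan-4-yl)[3-prenyl-4-(triisopropylsilyloxy)phenyl]methanone, via aryllithium 7 (not isolated)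
Conditions: n-BuLi, THF, −78 °C; then 6, −78 → −30 °C; aq NH4Cl
Reagents that add atoms: none
Why: Bromine–lithium exchange followed by the Weinreb ketone synthesis stops at the ketone stage, and at −78 °C neither the para-disposed aryl silyl ether, the prenyl group nor the stereocentre beside the amide carbonyl is affected.

Step 5
Reactants: 8 (S)-(2,2-dimethyl-1,3-dioxolan-4-yl)[3-prenyl-4-(triisopropylsilyloxy)phenyl]methanone
Product: 9 (R)-[(S)-2,2-dimethyl-1,3-dioxolan-4-yl][3-prenyl-4-(triisopropylsilyloxy)phenyl]methanol (anti)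
Conditions: RuCl[(S,S)-TsDPEN](p-cymene) (1 mol %), HCO2H/Et3N (5:2), CH2Cl2, 30 °C
Reagents that add atoms: none
Why: In this Noyori asymmetric transfer hydrogenation of an aryl ketone the (S,S) catalyst delivers hydride in the spatial sense that gives (S)-1-arylethanols, which here is labelled R because C3 outranks the aryl group, so C2 is set under catalyst control anti to the pool-derived C3 oxygen while alkene, acetonide and silyl ether stay untouched.

Step 6
Reactants: 9 anti alcohol; 10 trichloroethylene
Product: 13 {4-[(R)-[(S)-2,2-dimethyl-1,3-dioxolan-4-yl](ethynyloxy)methyl]-2-prenylphenoxy}triisopropylsilane, via dichlorovinyl ether 11 (not isolated), via lithium alkoxyacetylide 12 (not isolated)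
Conditions: KH, THF, 0 °C → rt; 10, −60 °C → rt; then n-BuLi (2.5 equiv), −78 → −40 °C; H2O, −78 °C; Et3N-deactivated silica, product kept cold and used at once
Reagents that add atoms: none
Why: The potassium alkoxide adds to dichloroacetylene released from trichloroethylene to give the (E)-1,2-dichlorovinyl ether, and n-BuLi then causes elimination and chlorine–lithium exchange to the alkoxyacetylide that water protonates, which is the standard trichloroethylene route to alkynyl ethers of hindered secondary and benzylic alcohols, and here the acetonide cannot migrate to the alkoxide and the C2–O bond is never broken.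

Step 7
Reactants: 14 4-methylpent-3-en-1-ol; 15 1-(triphenylphosphoranylidene)propan-2-one
Product: 17 (E)-7-methylocta-3,6-dien-2-one, via 4-methylpent-3-enal 16 (not isolated)
Conditions: DMP, CH2Cl2, 0 °C → rt; then 15 (2.5 equiv), same flask, rt
Reagents that add atoms: none
Why: Dess–Martin oxidation under non-basic conditions gives the isomerisation-prone beta,gamma-unsaturated aldehyde, which the stabilised ylide intercepts in the same flask in an E-selective Wittig reaction before the double bond can move into conjugation.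

Step 8
Reactants: 17 (E)-7-methylocta-3,6-dien-2-one
Product: 19 (E)-1-diazo-7-methylocta-3,6-dien-2-one, via trifluoroacetyl ketone 18 (not isolated)
Conditions: LiN(SiMe3)2, THF, −78 °C; CF3CO2CH2CF3; 5% aq HCl wash; then MsN3, Et3N, H2O (1 equiv), MeCN, rt
Reagents that add atoms: mesyl azide, CS(=O)(=O)N=[N+]=[N-]; 2,2,2-trifluoroethyl trifluoroacetate, O=C(OCC(F)(F)F)C(F)(F)F (its acyl group stays only in 18)
Why: Detrifluoroacetylative diazo transfer, that is kinetic deprotonation at the methyl group, Claisen-type trifluoroacetylation to activate that carbon and diazo transfer with loss of the trifluoroacetyl group, is the established access to alpha,beta-unsaturated diazomethyl ketones, which do not form cleanly from enoyl chlorides and diazomethane.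

Step 9
Reactants: 13 ethynyl ether of the anti alcohol; 19 (E)-1-diazo-7-methylocta-3,6-dien-2-one
Product: 24 5-{(R)-[(S)-2,2-dimethyl-1,3-dioxolan-4-yl][3-prenyl-4-(triisopropylsilyloxy)phenyl]methoxy}-2-prenylphenol, via vinylketene 20 (not isolated), via alkenylcyclobutenone 21 (not isolated), via dienylketene 22 (not isolated), via cyclohexadienone 23 (not isolated)
Conditions: 13 (1 equiv), 19 (2 equiv, added in portions), degassed CH2Cl2, hν (medium-pressure Hg lamp, Pyrex), 15–20 °C until 13 is consumed; then solvent change to toluene, 100 °C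
Reagents that add atoms: none
Why: Light expels N2 from 19 and the alkenyl group shifts to the carbene carbon (Wolff rearrangement, which itself makes C4a–C5) to give vinylketene 20, whose carbonyl carbon is attacked by the nucleophilic terminal carbon of 13 in a polarity-matched [2+2] cycloaddition that forms C7–C8 and C4a–C8a in cyclobutenone 21. On heating, and in part already under irradiation, 21 breaks its C7–C4a bond by four-electron electrocyclic ring opening to dienylketene 22, and ring A then closes by six-electron electrocyclisation forming C6–C7, after which cyclohexadienone 23 tautomerises to phenol 24. This is the second-generation Danheiser benzannulation, well documented for alkenyl diazo ketones and alkoxyacetylenes and applied here to a more elaborate alkoxyacetylene, and ynol ethers of very hindered secondary benzylic alcohols are known to add ketenes readily. No lasting stereocentre is created, since those of 21 and 23 vanish on aromatisation, and C2 and C3 are spectators because the C2–O1 bond is never broken. The only selectivity required is regiochemical and is fixed by the oxygen-polarised triple bond, which puts O1 meta to the new hydroxyl and the prenyl-bearing carbon ortho to it. Because secondary benzylic ethynyl ethers rearrange or lose ketene on warming, 13 is the limiting partner and is consumed at or below 20 °C before any heat is applied, and Pyrex-filtered light spares the aryl ether chromophores.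

Step 10
Reactants: 24 benzannulation product
Product: 25 (2S,3R)-3-(3-hydroxy-4-prenylphenoxy)-3-[3-prenyl-4-(triisopropylsilyloxy)phenyl]propane-1,2-diol
Conditions: AcOH/THF/H2O (3:1:1), 40 °C
Reagents that add atoms: none
Why: Hydrolysis of a terminal acetonide in aqueous acetic acid uses an acid too weak to protonate the prenyl alkenes, to cyclise the ortho-prenylphenol to a chroman, to ionise the C2–O1 ether or to cleave the aryl silyl ether.

Step 11
Reactants: 25 phenol diol
Product: 26 tris(tert-butyldimethylsilyl) ether of 25 (O3, O4 and O7 silylated)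
Conditions: TBSOTf (4 equiv), 2,6-lutidine, CH2Cl2, −40 → 0 °C
Reagents that add atoms: tert-butyldimethylsilyl triflate, CC(C)(C)[Si](C)(C)OS(=O)(=O)C(F)(F)F
Why: Exhaustive silylation with the reactive triflate and a hindered base covers the phenol, the primary and the hindered secondary hydroxyl in one operation, and the bulky group on O7 will later shield C8.

Step 12
Reactants: 26 tris(tert-butyldimethylsilyl) ether
Product: 27 (2S,3R)-2-(tert-butyldimethylsilyloxy)-3-[3-(tert-butyldimethylsilyloxy)-4-prenylphenoxy]-3-[3-prenyl-4-(triisopropylsilyloxy)phenyl]propan-1-ol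
Conditions: CSA (0.1 equiv), MeOH/CH2Cl2 (1:1), −10 → 0 °C
Reagents that add atoms: none
Why: Acid-catalysed methanolysis discriminates by steric access, so the primary silyl ether is lost far faster than the secondary one flanked by C2, while aryl silyl ethers are the least sensitive to acid.

Step 13
Reactants: 27 primary alcohol
Product: 28 (2R,3R)-2-(tert-butyldimethylsilyloxy)-3-[3-(tert-butyldimethylsilyloxy)-4-prenylphenoxy]-3-[3-prenyl-4-(triisopropylsilyloxy)phenyl]propanoic acid
Conditions: TEMPO (0.2 equiv), PhI(OAc)2 (2.5 equiv), CH2Cl2/H2O (2:1), rt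
Reagents that add atoms: water, O
Why: The oxoammonium-mediated TEMPO/PhI(OAc)2 oxidation takes a primary alcohol through the aldehyde hydrate to the acid under nearly neutral conditions that tolerate trisubstituted alkenes and silyl ethers and give the transient aldehyde no base with which to epimerise C3 or expel the beta-aryloxy group.

Step 14
Reactants: 28 acid
Product: 30 (2R,3R)-3,7-bis(tert-butyldimethylsilyloxy)-6-prenyl-2-[3-prenyl-4-(triisopropylsilyloxy)phenyl]chroman-4-one, via mixed anhydride 29 (not isolated)
Conditions: (CF3CO)2O (2 equiv), CH2Cl2 (high dilution), 0 °C → rt; cold aq NaHCO3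
Reagents that add atoms: trifluoroacetic anhydride, O=C(OC(=O)C(F)(F)F)C(F)(F)F (its acyl group stays only in 29)
Why: Intramolecular Friedel–Crafts acylation through the mixed trifluoroacetic anhydride is the standard mild closure of 3-aryloxypropanoic acids of activated arenes to chroman-4-ones, attack coming from C4a (ortho to O1, para to the 7-silyloxy group) because C8 is buried between two oxygen substituents and ring B offers only unactivated positions, with no Lewis acid and no free acylium ion that could lose CO, and the 2,3-trans arrangement carried in from 28 is also the more stable one.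

Step 15
Reactants: 30 protected flavanonol
Product: 31 lespeflorin B1
Conditions: HF·pyridine, pyridine, THF, 0 °C → rt (plastic vessel)
Reagents that add atoms: none
Why: Fluoride-driven cleavage of all three silyl ethers with pyridine-buffered HF avoids the base that would open or epimerise ring C of a flavanonol and is not acidic enough to cyclise the liberated ortho-prenylphenols.

Compound list
1 | 4-bromophenol | Oc1ccc(Br)cc1 | starting material
2 | prenyl bromide (1-bromo-3-methylbut-2-ene) | CC(C)=CCBr | starting material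
3 | 4-bromo-2-prenylphenol | CC(C)=CCc1cc(Br)ccc1O | intermediate
4 | (4-bromo-2-prenylphenoxy)triisopropylsilane | CC(C)=CCc1cc(Br)ccc1O[Si](C(C)C)(C(C)C)C(C)C | intermediate
5 | methyl (S)-2,2-dimethyl-1,3-dioxolane-4-carboxylate | COC(=O)[C@@H]1COC(C)(C)O1 | starting material
6 | (S)-N-methoxy-N,2,2-trimethyl-1,3-dioxolane-4-carboxamide | CON(C)C(=O)[C@@H]1COC(C)(C)O1 | intermediate
7 | [3-prenyl-4-(triisopropylsilyloxy)phenyl]lithium | CC(C)=CCc1cc([Li])ccc1O[Si](C(C)C)(C(C)C)C(C)C | intermediate
8 | (S)-(2,2-dimethyl-1,3-dioxolan-4-yl)[3-prenyl-4-(triisopropylsilyloxy)phenyl]methanone | CC(C)=CCc1cc(C(=O)[C@@H]2COC(C)(C)O2)ccc1O[Si](C(C)C)(C(C)C)C(C)C | intermediate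
9 | (R)-[(S)-2,2-dimethyl-1,3-dioxolan-4-yl][3-prenyl-4-(triisopropylsilyloxy)phenyl]methanol, anti | CC(C)=CCc1cc([C@@H](O)[C@@H]2COC(C)(C)O2)ccc1O[Si](C(C)C)(C(C)C)C(C)C | intermediate
10 | trichloroethylene | ClC=C(Cl)Cl | starting material
11 | (E)-1,2-dichlorovinyl ether of 9 | CC(C)=CCc1cc([C@@H](O/C(Cl)=C\Cl)[C@@H]2COC(C)(C)O2)ccc1O[Si](C(C)C)(C(C)C)C(C)C | intermediate
12 | lithium alkoxyacetylide derived from 9 | CC(C)=CCc1cc([C@@H](OC#C[Li])[C@@H]2COC(C)(C)O2)ccc1O[Si](C(C)C)(C(C)C)C(C)C | intermediate
13 | ethynyl ether of 9, C2 R and C3 S | CC(C)=CCc1cc([C@@H](OC#C)[C@@H]2COC(C)(C)O2)ccc1O[Si](C(C)C)(C(C)C)C(C)C | intermediate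
14 | 4-methylpent-3-en-1-ol | CC(C)=CCCO | starting material
15 | 1-(triphenylphosphoranylidene)propan-2-one | CC(=O)C=P(c1ccccc1)(c1ccccc1)c1ccccc1 | starting material
16 | 4-methylpent-3-enal | CC(C)=CCC=O | intermediate
17 | (E)-7-methylocta-3,6-dien-2-one | CC(=O)/C=C/CC=C(C)C | intermediate
18 | (E)-1,1,1-trifluoro-9-methyldeca-5,8-diene-2,4-dione | O=C(C(F)(F)F)CC(=O)/C=C/CC=C(C)C | intermediate
19 | (E)-1-diazo-7-methylocta-3,6-dien-2-one | [N-]=[N+]=CC(=O)/C=C/CC=C(C)C | intermediate
20 | (E)-7-methylocta-1,3,6-trien-1-one (vinylketene) | O=C=C/C=C/CC=C(C)C | intermediate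
21 | 3-alkoxy-4-[(E)-5-methylhexa-1,4-dienyl]cyclobut-2-enone, alkoxy being the C2 oxygen of 13, ring carbon 4 unassigned | CC(C)=CCc1cc([C@@H](OC3=CC(=O)C3/C=C/CC=C(C)C)[C@@H]2COC(C)(C)O2)ccc1O[Si](C(C)C)(C(C)C)C(C)C | intermediate
22 | 3-alkoxy-9-methyldeca-1,3,5,8-tetraen-1-one (dienylketene, ketene and alkenyl cis on C3=C4) | CC(C)=CCc1cc([C@@H](OC(/C=C=O)=C/C=C/CC=C(C)C)[C@@H]2COC(C)(C)O2)ccc1O[Si](C(C)C)(C(C)C)C(C)C | intermediate
23 | 3-alkoxy-6-prenylcyclohexa-2,4-dien-1-one, ring carbon 6 unassigned | CC(C)=CCc1cc([C@@H](OC3=CC(=O)C(CC=C(C)C)C=C3)[C@@H]2COC(C)(C)O2)ccc1O[Si](C(C)C)(C(C)C)C(C)C | intermediate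
24 | 5-{(R)-[(S)-2,2-dimethyl-1,3-dioxolan-4-yl][3-prenyl-4-(triisopropylsilyloxy)phenyl]methoxy}-2-prenylphenol | CC(C)=CCc1cc([C@@H](Oc3ccc(CC=C(C)C)c(O)c3)[C@@H]2COC(C)(C)O2)ccc1O[Si](C(C)C)(C(C)C)C(C)C | intermediate
25 | (2S,3R)-3-(3-hydroxy-4-prenylphenoxy)-3-[3-prenyl-4-(triisopropylsilyloxy)phenyl]propane-1,2-diol | CC(C)=CCc1cc([C@@H](Oc3ccc(CC=C(C)C)c(O)c3)[C@@H](O)CO)ccc1O[Si](C(C)C)(C(C)C)C(C)C | intermediate
26 | tris(tert-butyldimethylsilyl) ether of 25 | CC(C)=CCc1cc([C@@H](Oc3ccc(CC=C(C)C)c(O[Si](C)(C)C(C)(C)C)c3)[C@@H](O[Si](C)(C)C(C)(C)C)CO[Si](C)(C)C(C)(C)C)ccc1O[Si](C(C)C)(C(C)C)C(C)C | intermediate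
27 | (2S,3R)-2-(tert-butyldimethylsilyloxy)-3-[3-(tert-butyldimethylsilyloxy)-4-prenylphenoxy]-3-[3-prenyl-4-(triisopropylsilyloxy)phenyl]propan-1-ol | CC(C)=CCc1cc([C@@H](Oc3ccc(CC=C(C)C)c(O[Si](C)(C)C(C)(C)C)c3)[C@@H](O[Si](C)(C)C(C)(C)C)CO)ccc1O[Si](C(C)C)(C(C)C)C(C)C | intermediate
28 | (2R,3R)-2-(tert-butyldimethylsilyloxy)-3-[3-(tert-butyldimethylsilyloxy)-4-prenylphenoxy]-3-[3-prenyl-4-(triisopropylsilyloxy)phenyl]propanoic acid | CC(C)=CCc1cc([C@@H](Oc3ccc(CC=C(C)C)c(O[Si](C)(C)C(C)(C)C)c3)[C@@H](O[Si](C)(C)C(C)(C)C)C(=O)O)ccc1O[Si](C(C)C)(C(C)C)C(C)C | intermediate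
29 | mixed anhydride of 28 and trifluoroacetic acid | CC(C)=CCc1cc([C@@H](Oc3ccc(CC=C(C)C)c(O[Si](C)(C)C(C)(C)C)c3)[C@@H](O[Si](C)(C)C(C)(C)C)C(=O)OC(=O)C(F)(F)F)ccc1O[Si](C(C)C)(C(C)C)C(C)C | intermediate
30 | (2R,3R)-3,7-bis(tert-butyldimethylsilyloxy)-6-prenyl-2-[3-prenyl-4-(triisopropylsilyloxy)phenyl]chroman-4-one | CC(C)=CCc1cc([C@H]2Oc3cc(O[Si](C)(C)C(C)(C)C)c(CC=C(C)C)cc3C(=O)[C@@H]2O[Si](C)(C)C(C)(C)C)ccc1O[Si](C(C)C)(C(C)C)C(C)C | intermediate
31 | lespeflorin B1, (2R,3R)-3,7-dihydroxy-2-(4-hydroxy-3-prenylphenyl)-6-prenylchroman-4-one | CC(C)=CCc1cc([C@H]2Oc3cc(O)c(CC=C(C)C)cc3C(=O)[C@@H]2O)ccc1O | target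

Total step count: 15.
Longest linear sequence: 12 steps (1, 2, 4, 5, 6, 9, 10, 11, 12, 13, 14, 15). Steps 3, 7 and 8 are convergent side branches.

Steps most likely to fail

Step 9 (key step).
- What may go wrong: The ethynyl ether may be lost before it meets the ketene, by sigmatropic shift into ring B, by retro-ene loss of ketene or by adventitious hydration. The vinylketene may dimerise faster than it is trapped. Surplus ketene may acylate the phenol as it forms.
- Fallback, from 8 back to 24: Ring A is brought in preformed and the C2–O1 bond is made by substitution. Ketone 8 would be reduced with LiBH(s-Bu)3 (THF, −78 °C, Felkin–Anh control) to the syn alcohol (S)-[(S)-2,2-dimethyl-1,3-dioxolan-4-yl][3-prenyl-4-(triisopropylsilyloxy)phenyl]methanol F1. Resorcinol would be C-prenylated with 2 (aqueous KOH, rt) to 4-prenylresorcinol F2. Mitsunobu etherification of F1 with an excess of F2 (PPh3, DIAD, toluene, 0 °C) should invert C2, because the dioxolane oxygen next to it disfavours ionisation. It should engage the less hindered hydroxyl para to the prenyl chain, which gives 24.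

Step 14.
- What may go wrong: The liberated trifluoroacetic acid may protonate the prenyl alkenes. The para-silyloxy-stabilised benzylic C2–O1 bond may ionise. The anhydride may be too sluggish at a temperature the substrate tolerates, or some attack may occur at C8.
- Fallback, from 28 back to 30: The acyl electrophile is replaced by a nitrilium ion generated cold in the presence of a pyridine base. Acid 28 would be coupled with cyclohexylamine (EDC·HCl, HOBt, CH2Cl2) to the N-cyclohexyl amide F3. Tf2O and 2-fluoropyridine (CH2Cl2, −78 → 0 °C) would dehydrate it to the nitrilium triflate F4, which cannot lose CO. C4a captures F4 in a Houben–Hoesch-type closure to the cyclic N-cyclohexyl ketimine F5. Hydrolysis with aqueous citric acid in THF gives 30.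

Step 6.
- What may go wrong: The potassium alkoxide may attack the aryl silyl ether of a second molecule. The hindered alkoxide may add sluggishly. The sensitive ethynyl ether may decompose during isolation.
- Fallback, from 9 back to 13: No alkoxide is generated. Alcohol 9 would be formylated (acetic formic anhydride, pyridine, 0 °C) to the formate F6. Dichloromethylenation of the formyl group (PPh3, CCl4, THF, 60 °C) would give the 2,2-dichlorovinyl ether F7. Treatment with n-BuLi (2.2 equiv, THF, −78 °C) and then water gives 13.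

Further compounds
F1 | step 9 | (S)-[(S)-2,2-dimethyl-1,3-dioxolan-4-yl][3-prenyl-4-(triisopropylsilyloxy)phenyl]methanol, syn | CC(C)=CCc1cc([C@H](O)[C@@H]2COC(C)(C)O2)ccc1O[Si](C(C)C)(C(C)C)C(C)C
F2 | step 9 | 4-prenylresorcinol (4-(3-methylbut-2-en-1-yl)benzene-1,3-diol) | CC(C)=CCc1ccc(O)cc1O
F3 | step 14 | N-cyclohexyl amide of 28 | CC(C)=CCc1cc([C@@H](Oc3ccc(CC=C(C)C)c(O[Si](C)(C)C(C)(C)C)c3)[C@@H](O[Si](C)(C)C(C)(C)C)C(=O)NC4CCCCC4)ccc1O[Si](C(C)C)(C(C)C)C(C)C
F4 | step 14 | N-cyclohexylnitrilium triflate derived from F3 | CC(C)=CCc1cc([C@@H](Oc3ccc(CC=C(C)C)c(O[Si](C)(C)C(C)(C)C)c3)[C@@H](O[Si](C)(C)C(C)(C)C)C#[N+]C4CCCCC4)ccc1O[Si](C(C)C)(C(C)C)C(C)C.[O-]S(=O)(=O)C(F)(F)F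
F5 | step 14 | N-cyclohexyl ketimine of 30 | CC(C)=CCc1cc([C@H]2Oc3cc(O[Si](C)(C)C(C)(C)C)c(CC=C(C)C)cc3C(=NC4CCCCC4)[C@@H]2O[Si](C)(C)C(C)(C)C)ccc1O[Si](C(C)C)(C(C)C)C(C)C
F6 | step 6 | formate of 9 | CC(C)=CCc1cc([C@@H](OC=O)[C@@H]2COC(C)(C)O2)ccc1O[Si](C(C)C)(C(C)C)C(C)C
F7 | step 6 | 2,2-dichlorovinyl ether of 9 | CC(C)=CCc1cc([C@@H](OC=C(Cl)Cl)[C@@H]2COC(C)(C)O2)ccc1O[Si](C(C)C)(C(C)C)C(C)C
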